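**Assumption:** the target is read as (−)-epigallocatechin-3-O-gallate-(4β→8)-(−)-epigallocatechin (upper unit 2R,3R,4R; lower unit 2R,3R); the O-benzylated building blocks 1, 4 and 7 are bought.

## Retrosynthetic overview

1. Target 13 ⇐ global hydrogenolysis of the trideca-O-benzyl ether 12.
2. 12 ⇐ one-flask triple Friedel–Crafts reaction of α-galloyloxy aldehyde 9 with aryl glycidyl ether 5. It forms C4'–C4a' (lower pyran ring), C4–C4a (upper pyran ring) and the C4–C8' interflavan bond.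
3. 9 ⇐ 5 by one-carbon homologation to the vinyl carbinol, galloylation and C=C cleavage, so both flavan units come from the single chiral ether 5.
4. 5 ⇐ Mitsunobu inversion with phenol 4 of erythro epoxy alcohol 3 ⇐ Sharpless kinetic resolution of vinyl carbinol 2 ⇐ aldehyde 1.
5. Ring order: the oxirane (step 2) is the only ring made early; the two pyran rings are closed last, together, in step 7 (lower ring first, then upper ring, then capture of the C4 cation).

## Route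

Step 1
Reactants: 1 3,4,5-tris(benzyloxy)benzaldehyde
Product: 2 rac-1-[3,4,5-tris(benzyloxy)phenyl]prop-2-en-1-ol
Conditions: CH2=CHMgBr (1.2 equiv), THF, −78 → 0 °C; aq NH4Cl
Reagents that add atoms: vinylmagnesium bromide, C=C[Mg]Br
Why: Grignard 1,2-addition to a non-enolisable aryl aldehyde gives the racemic allylic alcohol, whose stereocentre is resolved in the next step.

Step 2
Reactants: 2 rac-1-[3,4,5-tris(benzyloxy)phenyl]prop-2-en-1-ol
Product: 3 (S)-[(2R)-oxiran-2-yl][3,4,5-tris(benzyloxy)phenyl]methanol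
Conditions: Ti(OiPr)4 (0.1 equiv), L-(+)-DIPT (0.15 equiv), t-BuOOH (0.5 equiv), 4 Å molecular sieves, CH2Cl2, −20 °C, stopped near 45% conversion
Reagents that add atoms: tert-butyl hydroperoxide, CC(C)(C)OO
Why: Sharpless asymmetric epoxidation run as a kinetic resolution: with L-(+)-DIPT the (R)-carbinol is epoxidised much faster than the (S)-carbinol and almost only to the erythro epoxy alcohol, which sets the carbinol centre (S) and the oxirane centre (R, the later C3), while (S)-2 stays behind and is separated.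

Step 3
Reactants: 3 (S)-[(2R)-oxiran-2-yl][3,4,5-tris(benzyloxy)phenyl]methanol; 4 3,5-bis(benzyloxy)phenol
Product: 5 (2R)-2-{(R)-[3,5-bis(benzyloxy)phenoxy][3,4,5-tris(benzyloxy)phenyl]methyl}oxirane
Conditions: 4 (1.2 equiv), PPh3 (1.3 equiv), DIAD (1.3 equiv), toluene, 0 °C → rt
Reagents that add atoms: none
Why: Mitsunobu etherification with SN2 inversion at the benzylic carbinol converts the erythro epoxy alcohol into the threo aryl glycidyl ether and sets the later C2 as R (2,3-cis), the neighbouring oxirane disfavouring ionisation and surviving the neutral conditions.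

Step 4
Reactants: 5 (2R)-2-{(R)-[3,5-bis(benzyloxy)phenoxy][3,4,5-tris(benzyloxy)phenyl]methyl}oxirane
Product: 6 (1R,2R)-1-[3,5-bis(benzyloxy)phenoxy]-1-[3,4,5-tris(benzyloxy)phenyl]but-3-en-2-ol
Conditions: Me3S+ I− (4 equiv), n-BuLi (3.8 equiv), THF, −10 °C; then 5, −10 °C → rt
Reagents that add atoms: trimethylsulfonium iodide, C[S+](C)C.[I-]
Why: Epoxide-to-allylic-alcohol homologation with dimethylsulfonium methylide (the ylide opens the terminal oxirane carbon and elimination of Me2S gives the vinyl carbinol) breaks no bond at either stereocentre, so both are retained.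

Step 5
Reactants: 6 (1R,2R)-1-[3,5-bis(benzyloxy)phenoxy]-1-[3,4,5-tris(benzyloxy)phenyl]but-3-en-2-ol; 7 3,4,5-tris(benzyloxy)benzoic acid
Product: 8 (1R,2R)-1-[3,5-bis(benzyloxy)phenoxy]-1-[3,4,5-tris(benzyloxy)phenyl]but-3-en-2-yl 3,4,5-tris(benzyloxy)benzoate
Conditions: 7 (1.3 equiv), DCC (1.4 equiv), DMAP (0.3 equiv), CH2Cl2, rt
Reagents that add atoms: none
Why: Steglich esterification acylates the only free hydroxyl with retention, placing the gallate on the later upper C3 oxygen before any second hydroxyl exists in the molecule.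

Step 6
Reactants: 8 (1R,2R)-1-[3,5-bis(benzyloxy)phenoxy]-1-[3,4,5-tris(benzyloxy)phenyl]but-3-en-2-yl 3,4,5-tris(benzyloxy)benzoate
Product: 9 (2S,3R)-3-[3,5-bis(benzyloxy)phenoxy]-1-oxo-3-[3,4,5-tris(benzyloxy)phenyl]propan-2-yl 3,4,5-tris(benzyloxy)benzoate
Conditions: OsO4 (2 mol%), NaIO4 (4 equiv), 2,6-lutidine (2 equiv), 1,4-dioxane/H2O 3:1, rt; crude 9 used at once
Reagents that add atoms: sodium periodate, [Na+].[O-]I(=O)(=O)=O; osmium tetroxide, O=[Os](=O)(=O)=O (catalytic oxygen carrier)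
Why: Lemieux–Johnson oxidative cleavage (OsO4 dihydroxylation, periodate glycol cleavage) turns the terminal vinyl group into the C4 aldehyde under lutidine buffering, leaving both stereocentres untouched (the descriptor at the α-carbon changes to S only through the priority change).

Step 7
Reactants: 5 (2R)-2-{(R)-[3,5-bis(benzyloxy)phenoxy][3,4,5-tris(benzyloxy)phenyl]methyl}oxirane (3.0 equiv); 9 (2S,3R)-3-[3,5-bis(benzyloxy)phenoxy]-1-oxo-3-[3,4,5-tris(benzyloxy)phenyl]propan-2-yl 3,4,5-tris(benzyloxy)benzoate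
Product: 12 trideca-O-benzyl epigallocatechin-3-O-gallate-(4β→8)-epigallocatechin, via pentabenzyl epigallocatechin 10 (not isolated), via 4-hydroxyflavan gallate 11 (not isolated)
Conditions: 5, AuCl3 (10 mol%), AgOTf (30 mol%), 4 Å molecular sieves, CH2Cl2, 0 °C, 1 h; then 9 (1.0 equiv) in CH2Cl2 added over 1 h at −20 °C, warm to 0 °C; Et3N quench
Reagents that add atoms: none
Why: Proposed new method: one Lewis-acid system drives three Friedel–Crafts events in one flask, namely (a) 6-endo epoxide–arene cycloalkylation of 5 to 10 with C2 and C3 untouched, (b) intramolecular hydroxyalkylation of the phloroglucinol-type aryl ether ring of 9 onto the activated aldehyde to close the upper pyran ring as 11, and (c) ionisation of the doubly activated C4–OH with loss of water to a cation bridged by the neighbouring 3-O-galloyl carbonyl, which C8 of 10 attacks anti to the C3–O bond to set C4 as R (3,4-trans, 4β), the reverse order of (b) and (c) giving the same product; the closest known reactions are the AuCl3/AgOTf-catalysed cycloalkylation of aryl glycidyl ethers to flavan-3-ols, the AuCl3-catalysed diarylation of aldehydes to triarylmethanes and the Lewis-acid coupling of 4-oxygenated flavan-3-yl esters with benzylated flavan-3-ols at C8.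

Step 8
Reactants: 12 trideca-O-benzyl epigallocatechin-3-O-gallate-(4β→8)-epigallocatechin
Product: 13 (−)-epigallocatechin-3-O-gallate-(4β→8)-(−)-epigallocatechin (CNP0194932.2)
Conditions: H2 (1 atm), Pd(OH)2/C (20 wt%), THF/MeOH/H2O 20:1:1, rt; filter, lyophilise
Reagents that add atoms: none
Why: Catalytic hydrogenolysis removes all thirteen benzyl ethers while the gallate ester, the interflavan C–C bond and the five stereocentres are unaffected under these neutral conditions.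

## Compound list

1 | 3,4,5-tris(benzyloxy)benzaldehyde | O=Cc1cc(OCc2ccccc2)c(OCc2ccccc2)c(OCc2ccccc2)c1 | starting material
2 | rac-1-[3,4,5-tris(benzyloxy)phenyl]prop-2-en-1-ol | C=CC(O)c1cc(OCc2ccccc2)c(OCc2ccccc2)c(OCc2ccccc2)c1 | intermediate
3 | (S)-[(2R)-oxiran-2-yl][3,4,5-tris(benzyloxy)phenyl]methanol (erythro) | C1O[C@H]1[C@@H](O)c1cc(OCc2ccccc2)c(OCc2ccccc2)c(OCc2ccccc2)c1 | intermediate
4 | 3,5-bis(benzyloxy)phenol | Oc1cc(OCc2ccccc2)cc(OCc2ccccc2)c1 | starting material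
5 | (2R)-2-{(R)-[3,5-bis(benzyloxy)phenoxy][3,4,5-tris(benzyloxy)phenyl]methyl}oxirane (threo) | C1O[C@H]1[C@H](Oc1cc(OCc2ccccc2)cc(OCc2ccccc2)c1)c1cc(OCc2ccccc2)c(OCc2ccccc2)c(OCc2ccccc2)c1 | intermediate
6 | (1R,2R)-1-[3,5-bis(benzyloxy)phenoxy]-1-[3,4,5-tris(benzyloxy)phenyl]but-3-en-2-ol | C=C[C@@H](O)[C@H](Oc1cc(OCc2ccccc2)cc(OCc2ccccc2)c1)c1cc(OCc2ccccc2)c(OCc2ccccc2)c(OCc2ccccc2)c1 | intermediate
7 | 3,4,5-tris(benzyloxy)benzoic acid | OC(=O)c1cc(OCc2ccccc2)c(OCc2ccccc2)c(OCc2ccccc2)c1 | starting material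
8 | (1R,2R)-1-[3,5-bis(benzyloxy)phenoxy]-1-[3,4,5-tris(benzyloxy)phenyl]but-3-en-2-yl 3,4,5-tris(benzyloxy)benzoate | C=C[C@@H](OC(=O)c1cc(OCc2ccccc2)c(OCc2ccccc2)c(OCc2ccccc2)c1)[C@H](Oc1cc(OCc2ccccc2)cc(OCc2ccccc2)c1)c1cc(OCc2ccccc2)c(OCc2ccccc2)c(OCc2ccccc2)c1 | intermediate
9 | (2S,3R)-3-[3,5-bis(benzyloxy)phenoxy]-1-oxo-3-[3,4,5-tris(benzyloxy)phenyl]propan-2-yl 3,4,5-tris(benzyloxy)benzoate | O=C[C@@H](OC(=O)c1cc(OCc2ccccc2)c(OCc2ccccc2)c(OCc2ccccc2)c1)[C@H](Oc1cc(OCc2ccccc2)cc(OCc2ccccc2)c1)c1cc(OCc2ccccc2)c(OCc2ccccc2)c(OCc2ccccc2)c1 | intermediate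
10 | (2R,3R)-5,7-bis(benzyloxy)-2-[3,4,5-tris(benzyloxy)phenyl]-3,4-dihydro-2H-chromen-3-ol (penta-O-benzyl-(−)-epigallocatechin) | O[C@@H]1Cc2c(OCc3ccccc3)cc(OCc3ccccc3)cc2O[C@@H]1c1cc(OCc2ccccc2)c(OCc2ccccc2)c(OCc2ccccc2)c1 | intermediate
11 | (2R,3R)-5,7-bis(benzyloxy)-4-hydroxy-2-[3,4,5-tris(benzyloxy)phenyl]-3,4-dihydro-2H-chromen-3-yl 3,4,5-tris(benzyloxy)benzoate (both C4 epimers, C4 left undefined) | OC1c2c(OCc3ccccc3)cc(OCc3ccccc3)cc2O[C@H](c2cc(OCc3ccccc3)c(OCc3ccccc3)c(OCc3ccccc3)c2)[C@@H]1OC(=O)c1cc(OCc2ccccc2)c(OCc2ccccc2)c(OCc2ccccc2)c1 | intermediate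
12 | (2R,3R,4R)-5,7-bis(benzyloxy)-4-{(2R,3R)-5,7-bis(benzyloxy)-3-hydroxy-2-[3,4,5-tris(benzyloxy)phenyl]-3,4-dihydro-2H-chromen-8-yl}-2-[3,4,5-tris(benzyloxy)phenyl]-3,4-dihydro-2H-chromen-3-yl 3,4,5-tris(benzyloxy)benzoate | O=C(O[C@@H]1[C@@H](c2c(OCc3ccccc3)cc(OCc3ccccc3)c3c2O[C@H](c2cc(OCc4ccccc4)c(OCc4ccccc4)c(OCc4ccccc4)c2)[C@H](O)C3)c2c(OCc3ccccc3)cc(OCc3ccccc3)cc2O[C@@H]1c1cc(OCc2ccccc2)c(OCc2ccccc2)c(OCc2ccccc2)c1)c1cc(OCc2ccccc2)c(OCc2ccccc2)c(OCc2ccccc2)c1 | intermediate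
13 | (2R,3R,4R)-5,7-dihydroxy-4-[(2R,3R)-3,5,7-trihydroxy-2-(3,4,5-trihydroxyphenyl)-3,4-dihydro-2H-chromen-8-yl]-2-(3,4,5-trihydroxyphenyl)-3,4-dihydro-2H-chromen-3-yl 3,4,5-trihydroxybenzoate | O=C(O[C@@H]1[C@@H](c2c(O)cc(O)c3c2O[C@H](c2cc(O)c(O)c(O)c2)[C@H](O)C3)c2c(O)cc(O)cc2O[C@@H]1c1cc(O)c(O)c(O)c1)c1cc(O)c(O)c(O)c1 | target

## Step count and risks

Total steps: 8. Longest linear sequence: 8 (1 → 2 → 3 → 5 → 6 → 8 → 9 → 12 → 13; compound 5 feeds both halves of step 7).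

The three steps most likely to fail:

**Step 7.** Three acid-driven events share one flask. The aldehyde may be arylated twice by 10 instead of closing its own ring, the C4 cation may attack C6 of 10 or a second dimer, and 9 may epimerise before it cyclises. The fallback sets out from 9 (with 5 as the source of the nucleophile) and comes back at 12. Aldehyde 9 is cyclised alone with BF3·OEt2 in CH2Cl2 containing methanol at −40 °C, so that the C4 cation is trapped as the isolable ether (2R,3R,4S)-5,7-bis(benzyloxy)-4-methoxy-2-[3,4,5-tris(benzyloxy)phenyl]-3,4-dihydro-2H-chromen-3-yl 3,4,5-tris(benzyloxy)benzoate F1. Separately, 5 is cyclised with AuCl3/AgOTf and 10 is isolated. F1 is then ionised with Me3SiOTf at −78 °C in the presence of 10 (3 equiv) to give 12. This replaces the cascade by a stepwise coupling of an isolated 4-alkoxy electrophile.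

**Step 3.** The carbinol is benzylic to a para-oxygenated ring, so partial ionisation could erode the inversion, and the oxirane could be opened. The fallback sets out from 1 and comes back at 5; it makes the aryl ether by epoxide opening instead of by displacement of an activated carbinol. Z-selective Horner–Wadsworth–Emmons olefination of 1 with ethyl 2-(diphenoxyphosphoryl)acetate (NaH, THF, −78 °C) gives ethyl (2Z)-3-[3,4,5-tris(benzyloxy)phenyl]prop-2-enoate F4, and i-Bu2AlH reduction gives (2Z)-3-[3,4,5-tris(benzyloxy)phenyl]prop-2-en-1-ol F5. Sharpless epoxidation with Ti(OiPr)4, D-(−)-DIPT and t-BuOOH then gives the cis-epoxy alcohol [(2R,3S)-3-[3,4,5-tris(benzyloxy)phenyl]oxiran-2-yl]methanol F6. The sodium phenoxide of 4 (NaOH, aqueous dioxane, 70 °C) opens F6 at the benzylic carbon with inversion to the threo diol (2R,3R)-3-[3,5-bis(benzyloxy)phenoxy]-3-[3,4,5-tris(benzyloxy)phenyl]propane-1,2-diol F7. Selective primary tosylation (TsCl, pyridine) gives (2R,3R)-3-[3,5-bis(benzyloxy)phenoxy]-2-hydroxy-3-[3,4,5-tris(benzyloxy)phenyl]propyl 4-methylbenzenesulfonate F8, which NaH in THF closes to the terminal oxirane 5.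

**Step 6.** Aldehyde 9 is an α-acyloxy-β-aryloxy aldehyde. It can epimerise at the α-carbon or lose the phenoxide by β-elimination during cleavage or handling. The fallback sets out from 5 and comes back at 12; it installs the C4 leaving group by oxidation of a preformed flavan instead of carrying an aldehyde. Compound 5 is cyclised with AuCl3/AgOTf and 10 is isolated. Part of 10 is esterified with 7 (DCC, DMAP) to (2R,3R)-5,7-bis(benzyloxy)-2-[3,4,5-tris(benzyloxy)phenyl]-3,4-dihydro-2H-chromen-3-yl 3,4,5-tris(benzyloxy)benzoate F2. Benzylic oxidation of F2 with DDQ in CH2Cl2 containing 2-ethoxyethanol gives (2R,3R,4S)-5,7-bis(benzyloxy)-4-(2-ethoxyethoxy)-2-[3,4,5-tris(benzyloxy)phenyl]-3,4-dihydro-2H-chromen-3-yl 3,4,5-tris(benzyloxy)benzoate F3. F3 is ionised with Me3SiOTf at −78 °C in the presence of the remaining 10 (3 equiv) to give 12.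

## Further compounds

F1 | step 7 | (2R,3R,4S)-5,7-bis(benzyloxy)-4-methoxy-2-[3,4,5-tris(benzyloxy)phenyl]-3,4-dihydro-2H-chromen-3-yl 3,4,5-tris(benzyloxy)benzoate | O=C(O[C@@H]1[C@@H](OC)c2c(OCc3ccccc3)cc(OCc3ccccc3)cc2O[C@@H]1c1cc(OCc2ccccc2)c(OCc2ccccc2)c(OCc2ccccc2)c1)c1cc(OCc2ccccc2)c(OCc2ccccc2)c(OCc2ccccc2)c1
F2 | step 6 | (2R,3R)-5,7-bis(benzyloxy)-2-[3,4,5-tris(benzyloxy)phenyl]-3,4-dihydro-2H-chromen-3-yl 3,4,5-tris(benzyloxy)benzoate | O=C(O[C@@H]1Cc2c(OCc3ccccc3)cc(OCc3ccccc3)cc2O[C@@H]1c1cc(OCc2ccccc2)c(OCc2ccccc2)c(OCc2ccccc2)c1)c1cc(OCc2ccccc2)c(OCc2ccccc2)c(OCc2ccccc2)c1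
F3 | step 6 | (2R,3R,4S)-5,7-bis(benzyloxy)-4-(2-ethoxyethoxy)-2-[3,4,5-tris(benzyloxy)phenyl]-3,4-dihydro-2H-chromen-3-yl 3,4,5-tris(benzyloxy)benzoate | O=C(O[C@@H]1[C@@H](OCCOCC)c2c(OCc3ccccc3)cc(OCc3ccccc3)cc2O[C@@H]1c1cc(OCc2ccccc2)c(OCc2ccccc2)c(OCc2ccccc2)c1)c1cc(OCc2ccccc2)c(OCc2ccccc2)c(OCc2ccccc2)c1
F4 | step 3 | ethyl (2Z)-3-[3,4,5-tris(benzyloxy)phenyl]prop-2-enoate | CCOC(=O)/C=C\c1cc(OCc2ccccc2)c(OCc2ccccc2)c(OCc2ccccc2)c1
F5 | step 3 | (2Z)-3-[3,4,5-tris(benzyloxy)phenyl]prop-2-en-1-ol | OC/C=C\c1cc(OCc2ccccc2)c(OCc2ccccc2)c(OCc2ccccc2)c1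
F6 | step 3 | [(2R,3S)-3-[3,4,5-tris(benzyloxy)phenyl]oxiran-2-yl]methanol | OC[C@H]1O[C@H]1c1cc(OCc2ccccc2)c(OCc2ccccc2)c(OCc2ccccc2)c1
F7 | step 3 | (2R,3R)-3-[3,5-bis(benzyloxy)phenoxy]-3-[3,4,5-tris(benzyloxy)phenyl]propane-1,2-diol | OC[C@@H](O)[C@H](Oc1cc(OCc2ccccc2)cc(OCc2ccccc2)c1)c1cc(OCc2ccccc2)c(OCc2ccccc2)c(OCc2ccccc2)c1
F8 | step 3 | (2R,3R)-3-[3,5-bis(benzyloxy)phenoxy]-2-hydroxy-3-[3,4,5-tris(benzyloxy)phenyl]propyl 4-methylbenzenesulfonate | Cc1ccc(cc1)S(=O)(=O)OC[C@@H](O)[C@H](Oc1cc(OCc2ccccc2)cc(OCc2ccccc2)c1)c1cc(OCc2ccccc2)c(OCc2ccccc2)c(OCc2ccccc2)c1
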